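The product of this flask comes from left-handed substrate (L) and right-handed substrate (S), which meet one single-handed catalyst.

| flask | left-handed substrate | right-handed substrate | gas | free catalyst | remark | time |
|---|---|---|---|---|---|---|
| north-west | 23 mM | 23 mM | 7.4 mM (held) | 0.27 mM | run made earlier |  |
| south-east | 34 mM | 34 mM | 7.4 mM (held) | 0.27 mM | run made earlier |  |
| flask | 46 mM | 46 mM | 7.4 mM (held) | 0.27 mM |  | 6.0 h |

| run | time / h | left-handed substrate / % | right-handed substrate / % |
|---|---|---|---|
| north-west | 0.250 | 45.7 | 48.9 |
| north-west | 0.667 | 40.8 | 50.0 |
| north-west | 1.33 | 32.3 | 52.0 |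
| north-west | 2.00 | 23.0 | 48.7 |
| north-west | 3.00 | 12.3 | 49.8 |
| north-west | 4.00 | 6.1 | 46.6 |
| north-west | 5.00 | 1.3 | 48.8 |
| south-east | 0.417 | 45.3 | 50.7 |
| south-east | 0.667 | 43.6 | 51.4 |
| south-east | 0.833 | 40.5 | 50.7 |
| south-east | 1.33 | 37.0 | 48.3 |
| south-east | 2.00 | 29.8 | 47.8 |
| south-east | 3.00 | 20.5 | 50.4 |
| south-east | 5.00 | 9.8 | 48.4 |

(readings scatter by 1 percentage point)

* part of the left-handed substrate and right-handed substrate charged together that has reacted at 6.0 h
* excess of left-handed product over right-handed product in the product at 6.0 h
* excess of right-handed substrate over left-handed substrate among what is left of the two at 6.0 h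

The late readings look contradictory. The north-west run, near 8.12 mM of L, loses 4.92 mM/h. The south-east run, near 10.3 mM, has more L yet loses less, 3.64 mM/h. So I can't read the pace from L. I look at the ratio instead.

I assume that each catalyst intermediate is made as fast as it is used (a steady state) and that reagent holds steady. Each substrate then goes in proportion to its own concentration and the same free catalyst, and in the ratio of the two paces the amount of working catalyst cancels. With ℓ and σ the shares of L and S left of their own charges:

ln ℓ = s · ln σ

The north-west readings from 3.00 h on, averaged, give

s = 73.3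

This s is the selectivity factor, the pace of L over that of S at equal concentrations. It is a rough reading, since S has dropped 1.6 percentage points against a scatter of 1 point.

The forecast gives c = 38%, eP = 93% and eS = 57%, judging that “the catalyst is slowly dying”. I borrow its c and do not reckon my own. Neglecting S, that leaves ℓ = 24.0%, and σ = exp(ln ℓ / s) = 98.1%. I then get eP = 95.1% and eS = 60.7%, both above the forecast.

The flask gives c = 42.1%, eP = 95.5% and eS = 69.4%.

    free catalyst + left-handed substrate ⇌ catalyst intermediate A (K = 410 /M, k = 810 /M/min)
    free catalyst + right-handed substrate ⇌ catalyst intermediate B (K = 11.0 /M, k = 520 /M/min)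
    reagent + catalyst intermediate A → free catalyst + left-handed product (k = 77.0 /M/min)
    reagent + catalyst intermediate B → free catalyst + right-handed product (k = 25.0 /M/min)
    gas ⇌ reagent, rate k5*(csat - [reagent]) (kL = 0.160 /min)
    free catalyst ⇌ dormant form (K = 1.70, k = 0.00620 /min)
    2 free catalyst → spent catalyst (k = 11.0 /M/min)

At 6.0 h the flask holds 18% of its L charge and 98% of its S charge, both unbound, so L has less left than S, and eS stands 12 points above the forecast. Put through s, that L share gives an S share of 97.7%. In the neighbour flask with 0.46 mM of free catalyst, 0.61% of the L charge is left at 6.0 h, so s gives 93.3% for S, and that flask holds 94%.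

The earlier runs and the new flask are simulated with constants of no real substance; scatter was added.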